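**Retrosynthetic overview**
- Feature: ring B carries its oxygen at C3, para to the spiro carbon C6, so ring B is a phenol ring; C11, the ring A carbon bearing the methylidene, is the internal carbon of a terminal alkyne attacked by the phenol para carbon.
- Target 15 ⇐ α-bromoketone 14 (axial methyl to C3) ⇐ enone 12 (reductive bromination at C4) ⇐ dienone 10 (desymmetrising 1,4-reduction fixes C6).
- Dienone 10 ⇐ phenol alkyne 9 by gold-catalysed ipso 6-exo-dig hydroarylation, forming C6–C11 and closing ring A.
- 9 ⇐ phenol + bromohydrin 6 (para Friedel–Crafts alkylation through a bromine-bridged C7 cation; C8–Br already in place) ⇐ epoxide 5 ⇐ enyne 4 ⇐ 1 + 2.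
- Ring order: ring B is bought as phenol, ring A is closed in step 6, ring B is then saturated and functionalised.

Key step: step 6

Remark on labels: C6 is the spiro carbon; ring B is C1–C5 with C3 the oxygen-bearing carbon and C4 the brominated carbon (C2 in the systematic names of 14 and 15); ring A is C7 (CMe2), C8 (CHBr), C9, C10, C11 (C=CH2).
Assumption: which antipode of the bisphosphine in step 7 reduces the arm leading to (6R) cannot be predicted for this spiro substrate; the route is written with whichever one does so, and product analysis shows which arm was reduced.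

**Step 1**
Reactants: 1 ethynyltrimethylsilane; 2 5-bromo-2-methylpent-2-ene
Product: 4 trimethyl(6-methylhept-5-en-1-yn-1-yl)silane, via lithium (trimethylsilyl)acetylide 3 (not isolated)
Conditions: n-BuLi, THF, −78 °C; then 2, DMPU, −78 °C → rt
Reagents that add atoms: none
Why: Deprotonation of 1 gives the acetylide 3, which displaces the primary bromide of 2 in an SN2 alkylation once the polar cosolvent breaks up its aggregates; the silyl group blocks double alkylation and keeps the product non-volatile.

**Step 2**
Reactants: 4 trimethyl(6-methylhept-5-en-1-yn-1-yl)silane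
Product: 5 (3R)-2,2-dimethyl-3-[4-(trimethylsilyl)but-3-yn-1-yl]oxirane
Conditions: D-fructose-derived Shi ketone (30 mol %), KHSO5 (as the triple salt 2KHSO5·KHSO4·K2SO4), K2CO3, n-Bu4NHSO4, MeCN/CH2(OMe)2/aq. Na2B4O7 buffer, 0 °C
Reagents that add atoms: potassium peroxymonosulfate, [K+].[O-]S(=O)(=O)OO
Why: Shi asymmetric epoxidation, in which the chiral dioxirane transfers oxygen to the trisubstituted alkene through a spiro transition state; the D-fructose-derived ketone should give the (R)-epoxide for the Me2C=CH–CH2R class, setting the centre that becomes C8, and the silyl alkyne is inert.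

**Step 3**
Reactants: 5 (3R)-2,2-dimethyl-3-[4-(trimethylsilyl)but-3-yn-1-yl]oxirane
Product: 6 (3S)-3-bromo-2-methyl-7-(trimethylsilyl)hept-6-yn-2-ol
Conditions: Li2NiBr4 (THF solution, 1.5 equiv), THF, 0 °C → rt; aq. work-up
Reagents that add atoms: dilithium tetrabromonickelate, [Li+].[Li+].Br[Ni-2](Br)(Br)Br
Why: The soft bromide of Li2NiBr4 opens the epoxide by SN2 attack at the less substituted secondary carbon, so bromine enters with inversion and the (R)-epoxide should give the (S)-bromide with a free tertiary alcohol.

**Step 4**
Reactants: 6 (3S)-3-bromo-2-methyl-7-(trimethylsilyl)hept-6-yn-2-ol; 7 phenol (5 equiv)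
Product: 8 4-[(3S)-3-bromo-2-methyl-7-(trimethylsilyl)hept-6-yn-2-yl]phenol
Conditions: TfOH (5 mol %), (CF3)2CHOH, 0 °C, short reaction time; aq. NaHCO3 quench, no alkaline wash
Reagents that add atoms: none
Why: Dehydrative Friedel–Crafts alkylation in which acid in the ionising fluoro alcohol removes the tertiary hydroxyl as water with help from the neighbouring bromine and the bromine-bridged tertiary cation is opened at C7 by the para carbon of phenol (the pattern of arene alkylation by β-halo tertiary cations), while the C8–Br bond is never broken so the (S) configuration is carried over and the bulky silyl group keeps the tethered alkyne from competing.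

**Step 5**
Reactants: 8 4-[(3S)-3-bromo-2-methyl-7-(trimethylsilyl)hept-6-yn-2-yl]phenol
Product: 9 4-[(3S)-3-bromo-2-methylhept-6-yn-2-yl]phenol
Conditions: n-Bu4NF (1.2 equiv), AcOH (1.5 equiv), THF, 0 °C
Reagents that add atoms: none
Why: Fluoride-induced protodesilylation of the alkynylsilane, buffered with acetic acid because the phenoxide would expel the β-bromide by aryl participation to a spirocyclopropyl dienone (carbonate in methanol is therefore avoided).

**Step 6**
Reactants: 9 4-[(3S)-3-bromo-2-methylhept-6-yn-2-yl]phenol
Product: 10 (8S)-8-bromo-7,7-dimethyl-11-methylidenespiro[5.5]undeca-1,4-dien-3-one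
Conditions: [(t-Bu)2(2-biphenylyl)P]Au(NCMe)SbF6 (5 mol %), CH2Cl2 (0.02 M), 4 Å MS, rt
Reagents that add atoms: none
Why: The cationic monovalent gold phosphine complex binds the terminal alkyne and the ring carbon para to the hydroxyl (the ipso carbon carrying the tether) attacks the internal alkyne carbon C11 anti to gold, after which loss of the phenolic proton gives the cross-conjugated dienone and that proton cleaves the vinyl–gold bond to leave the C11 methylidene. The closest known reaction type is the gold-catalysed dearomative ipso-Friedel–Crafts alkenylation of phenols with tethered terminal alkynes, established mainly for five-membered ring closure. Ring A (C6–C7–C8–C9–C10–C11) closes in the 6-exo-dig mode by forming C6–C11, helped by the gem-dimethyl group at C7, and ring B is the former phenol ring. No stereocentre is created, because C6 still carries two identical enone arms, and the C8–Br bond is a spectator. The selectivity needed is ipso attack over other ring positions and over external nucleophiles: the carbons ortho to the tether are meta to the hydroxyl and would need a seven-membered ring, the carbons ortho to the hydroxyl cannot reach the alkyne, and dry, dilute, silver-free, acid-free conditions suppress hydration and ionisation of the C8 bromide through a phenonium ion.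

**Step 7**
Reactants: 10 (8S)-8-bromo-7,7-dimethyl-11-methylidenespiro[5.5]undeca-1,4-dien-3-one
Product: 12 (6R,8S)-8-bromo-7,7-dimethyl-11-methylidenespiro[5.5]undec-1-en-3-one, via diethoxy(methyl)silyl dienol ether 11 (not isolated)
Conditions: Cu(OAc)2 (5 mol %), DTBM-SEGPHOS (5.5 mol %) of the handedness that delivers the (6R) configuration, (EtO)2MeSiH (1.1 equiv), toluene, −20 °C; then 0.5 M HCl, THF, 0 °C, brief
Reagents that add atoms: none
Why: Copper hydride-catalysed desymmetrising 1,4-reduction of a 4,4-disubstituted cyclohexadienone, in which the chiral bisphosphine–CuH tells the two enone arms apart by the quaternary C7 versus the planar C11 on the spiro carbon and so makes C6 a stereocentre (R) under catalyst control, while the silyl dienol ether 11 is protected from a second reduction until it is hydrolysed.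

**Step 8**
Reactants: 12 (6R,8S)-8-bromo-7,7-dimethyl-11-methylidenespiro[5.5]undec-1-en-3-one
Product: 14 (2R,6R,8S)-2,8-dibromo-7,7-dimethyl-11-methylidenespiro[5.5]undecan-3-one, via dimethyl(phenyl)silyl enol ether 13 (not isolated)
Conditions: [(Ph3P)CuH]6 (5 mol %), PhMe2SiH (1.1 equiv), toluene, rt; then NBS (1.1 equiv), THF, −78 °C
Reagents that add atoms: N-bromosuccinimide, O=C1CCC(=O)N1Br
Why: Copper hydride conjugate reduction gives the regiodefined silyl enol ether 13 on the remaining arm and NBS brominates C4 on the face anti to the axial C11 of the spiro centre (the situation of 2α-bromination of 3-keto-5α-steroids), which should give the equatorial bromide, also the thermodynamically favoured epimer because an axial bromine would clash with C11, so any axial epimer can be equilibrated by bromide exchange (LiBr, acetone).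

**Step 9**
Reactants: 14 (2R,6R,8S)-2,8-dibromo-7,7-dimethyl-11-methylidenespiro[5.5]undecan-3-one
Product: 15 (2R,3R,6R,8S)-2,8-dibromo-3,7,7-trimethyl-11-methylidenespiro[5.5]undecan-3-ol
Conditions: MeAl(OAr)2 (Ar = 2,6-di-tert-butyl-4-methylphenyl; 3 equiv, made from Me3Al and 2 ArOH), toluene, −78 °C; then MeLi (3 equiv), −78 °C; H2O quench at −78 °C
Reagents that add atoms: methyllithium, [Li]C
Why: Carbonyl methylation under approach control by a bulky aluminium Lewis acid, which complexes the ketone on its open equatorial side so that methyllithium adds along the axial trajectory of the chair with C7 and the C4 bromine equatorial, placing methyl axial and cis to bromine and hydroxyl equatorial and trans to bromine (3R); the trans-diequatorial bromohydrin alkoxide is not aligned anti-periplanar for epoxide closure and is protonated cold before a ring flip could allow it.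

**Compound list**
1 | ethynyltrimethylsilane | C#C[Si](C)(C)C | starting material
2 | 5-bromo-2-methylpent-2-ene | CC(C)=CCCBr | starting material
3 | lithium (trimethylsilyl)acetylide | [Li]C#C[Si](C)(C)C | intermediate
4 | trimethyl(6-methylhept-5-en-1-yn-1-yl)silane | CC(C)=CCCC#C[Si](C)(C)C | intermediate
5 | (3R)-2,2-dimethyl-3-[4-(trimethylsilyl)but-3-yn-1-yl]oxirane | CC1(C)O[C@@H]1CCC#C[Si](C)(C)C | intermediate
6 | (3S)-3-bromo-2-methyl-7-(trimethylsilyl)hept-6-yn-2-ol | CC(C)(O)[C@@H](Br)CCC#C[Si](C)(C)C | intermediate
7 | phenol | Oc1ccccc1 | starting material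
8 | 4-[(3S)-3-bromo-2-methyl-7-(trimethylsilyl)hept-6-yn-2-yl]phenol | C[Si](C)(C)C#CCC[C@H](Br)C(C)(C)c1ccc(O)cc1 | intermediate
9 | 4-[(3S)-3-bromo-2-methylhept-6-yn-2-yl]phenol | C#CCC[C@H](Br)C(C)(C)c1ccc(O)cc1 | intermediate
10 | (8S)-8-bromo-7,7-dimethyl-11-methylidenespiro[5.5]undeca-1,4-dien-3-one | C=C1CC[C@H](Br)C(C)(C)C12C=CC(=O)C=C2 | intermediate
11 | {[(6R,8S)-8-bromo-7,7-dimethyl-11-methylidenespiro[5.5]undeca-1,3-dien-3-yl]oxy}diethoxy(methyl)silane | C=C1CC[C@H](Br)C(C)(C)[C@@]12CC=C(O[Si](C)(OCC)OCC)C=C2 | intermediate
12 | (6R,8S)-8-bromo-7,7-dimethyl-11-methylidenespiro[5.5]undec-1-en-3-one | C=C1CC[C@H](Br)C(C)(C)[C@@]12CCC(=O)C=C2 | intermediate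
13 | {[(6R,8S)-8-bromo-7,7-dimethyl-11-methylidenespiro[5.5]undec-2-en-3-yl]oxy}dimethyl(phenyl)silane | C=C1CC[C@H](Br)C(C)(C)[C@@]12CCC(O[Si](C)(C)c3ccccc3)=CC2 | intermediate
14 | (2R,6R,8S)-2,8-dibromo-7,7-dimethyl-11-methylidenespiro[5.5]undecan-3-one | C=C1CC[C@H](Br)C(C)(C)[C@@]12CCC(=O)[C@H](Br)C2 | intermediate
15 | (2R,3R,6R,8S)-2,8-dibromo-3,7,7-trimethyl-11-methylidenespiro[5.5]undecan-3-ol | C=C1CC[C@H](Br)C(C)(C)[C@@]12CC[C@@](C)(O)[C@H](Br)C2 | target

Total step count: 9. Longest linear sequence: 9 steps (1 or 2 to 15).

**Steps most likely to fail**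

Step 6. Closure of a six-membered ring beside the quaternary C7 may be slow enough that alkyne hydration or oligomerisation takes over. The cationic gold may also assist loss of the C8 bromide through the phenonium ion, with aryl migration and loss of configuration. Adventitious acid may trigger dienone–phenol rearrangement or migration of the exocyclic alkene into the ring. The fallback sets out from 9 and returns at 10, and replaces π-acid catalysis by a stoichiometric electrophile. ICl (NaHCO3, CH2Cl2, −78 °C) should form the iodonium of the alkyne, which the ipso carbon opens anti in the same 6-exo sense to give (8S,11E)-8-bromo-11-(iodomethylidene)-7,7-dimethylspiro[5.5]undeca-1,4-dien-3-one F1. The vinyl iodide is then removed with Pd(PPh3)4 (cat.), HCO2H and Et3N in DMF to give 10; oxidative addition to zerovalent palladium is much faster at the C(sp2)–I bond than at the neopentyl C(sp3)–Br bond. Ring iodination of the phenol is the competing process to watch.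

Step 4. The bridged cation may hand Br+ to phenol instead of being attacked at carbon, which releases alkene 4 and erodes configuration by alkene–bromonium exchange. The tethered alkyne may capture the cation. On prolonged exposure the product may ionise at C8 through the phenonium ion and suffer aryl migration. The fallback sets out from 5 and returns at 10, and puts the aryl group on first and the bromine last. Phenol opens epoxide 5 at the tertiary carbon in (CF3)2CHOH (Friedel–Crafts epoxide arylation, C8–O untouched) to give 4-[(3R)-3-hydroxy-2-methyl-7-(trimethylsilyl)hept-6-yn-2-yl]phenol F2. Both hydroxyls are silylated (TBSOTf, 2,6-lutidine) to tert-butyl{4-[(3R)-3-(tert-butyldimethylsilyloxy)-2-methyl-7-(trimethylsilyl)hept-6-yn-2-yl]phenoxy}dimethylsilane F3. K2CO3 in MeOH then frees the phenol and the alkyne together (no bromide is present, so base is harmless) to give 4-[(3R)-3-(tert-butyldimethylsilyloxy)-2-methylhept-6-yn-2-yl]phenol F4. The gold cyclisation of step 6, now free of any ionisable bromide, gives (8R)-8-(tert-butyldimethylsilyloxy)-7,7-dimethyl-11-methylidenespiro[5.5]undeca-1,4-dien-3-one F5, and n-Bu4NF gives (8R)-8-hydroxy-7,7-dimethyl-11-methylidenespiro[5.5]undeca-1,4-dien-3-one F6. An Appel bromination (CBr4, P(n-C8H17)3, toluene, 70 °C) replaces the neopentyl hydroxyl with inversion and returns to 10; the weak point is a slow SN2 at a neopentyl ring carbon.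

Step 7. The catalyst may discriminate poorly between the two enone arms, giving a mixture of C6 epimers. Premature hydrolysis of the dienol ether may lead to over-reduction to the saturated ketone. The copper hydride may also add to the 1,1-disubstituted alkene. The fallback sets out from 10 and returns at 12: biocatalytic desymmetrisation with a flavin-dependent ene-reductase of the Old Yellow Enzyme family (NADP+, glucose, glucose dehydrogenase, buffer with cosolvent). This reduction is known for 4,4-disubstituted cyclohexadienones and stops after one C=C bond; a panel covering both arm preferences is screened. This path makes no new compound (F0).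

Further compounds
F1 | step 6 | (8S,11E)-8-bromo-11-(iodomethylidene)-7,7-dimethylspiro[5.5]undeca-1,4-dien-3-one | I/C=C1\CC[C@H](Br)C(C)(C)C12C=CC(=O)C=C2
F2 | step 4 | 4-[(3R)-3-hydroxy-2-methyl-7-(trimethylsilyl)hept-6-yn-2-yl]phenol | C[Si](C)(C)C#CCC[C@@H](O)C(C)(C)c1ccc(O)cc1
F3 | step 4 | tert-butyl{4-[(3R)-3-(tert-butyldimethylsilyloxy)-2-methyl-7-(trimethylsilyl)hept-6-yn-2-yl]phenoxy}dimethylsilane | C[Si](C)(C)C#CCC[C@@H](O[Si](C)(C)C(C)(C)C)C(C)(C)c1ccc(O[Si](C)(C)C(C)(C)C)cc1
F4 | step 4 | 4-[(3R)-3-(tert-butyldimethylsilyloxy)-2-methylhept-6-yn-2-yl]phenol | C#CCC[C@@H](O[Si](C)(C)C(C)(C)C)C(C)(C)c1ccc(O)cc1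
F5 | step 4 | (8R)-8-(tert-butyldimethylsilyloxy)-7,7-dimethyl-11-methylidenespiro[5.5]undeca-1,4-dien-3-one | C=C1CC[C@@H](O[Si](C)(C)C(C)(C)C)C(C)(C)C12C=CC(=O)C=C2
F6 | step 4 | (8R)-8-hydroxy-7,7-dimethyl-11-methylidenespiro[5.5]undeca-1,4-dien-3-one | C=C1CC[C@@H](O)C(C)(C)C12C=CC(=O)C=C2
F0 | step 7 | none | none
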